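The target is numbered C1 (acetoxy carbon), C2 (ring CH2), C3 (CHBr), C4 (CMe2), C5 (CHCl), C6 (alkylidene carbon), C7 and C8 (CH2Br). Oxygen at C1 and bromine at C3 on either side of C2 mark a β-bromo ketone, so the cyclohexane is traced back to a 1-siloxybicyclo[3.1.0]hexane whose cyclopropane methylene is C2. One-electron oxidation breaks the fused C1–C3 bond: in a single operation the cyclopentane (C1, C3, C4, C5, C6) grows into the cyclohexanone and C3 takes up bromine trans to the C5 chlorine. The precursor already holds the C5 chloride, the C4 methyl groups and the Z-configured silyloxyethylidene at C6.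

Key step: step 6

Remark: C-labels in the step comments follow the numbering above; locants inside compound names follow nomenclature rules. Compounds 1 and 2 are catalogue compounds.

Assumption: the chloro-aldol 3 is taken to form mainly as the 2,3-trans, anti diastereomer; the carbinol centre is lost in step 3, so a different carbinol configuration would change only which fraction of the resolution in step 2 is carried on.

Step 1
Reactants: 1 4,4-dimethylcyclopent-2-en-1-one; 2 2-(tert-butyldiphenylsilyloxy)acetaldehyde
Product: 3 rac-(2S*,3R*)-3-chloro-2-[(1R*)-2-(tert-butyldiphenylsilyloxy)-1-hydroxyethyl]-4,4-dimethylcyclopentan-1-one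
Conditions: TiCl4 (1.2 equiv), CH2Cl2, −78 to −40 °C; cold aq NaHCO3
Reagents that add atoms: titanium tetrachloride, Cl[Ti](Cl)(Cl)Cl
Why: Halo-aldol reaction (conjugate addition of chloride followed by aldol capture), in which TiCl4 activates the enone, chloride adds to the β-carbon next to the quaternary centre (future C5) and the Cl3Ti enolate adds to the aldehyde through a closed transition state on the face anti to the new C–Cl bond, which should set the trans C5/C6 and anti carbinol relationships in racemic form.

Step 2
Reactants: 3 rac-(2S*,3R*)-3-chloro-2-[(1R*)-2-(tert-butyldiphenylsilyloxy)-1-hydroxyethyl]-4,4-dimethylcyclopentan-1-one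
Product: 4 (2S,3R)-3-chloro-2-[(1R)-2-(tert-butyldiphenylsilyloxy)-1-hydroxyethyl]-4,4-dimethylcyclopentan-1-one
Conditions: Burkholderia cepacia lipase (immobilised), vinyl acetate, tBuOMe, 30 °C, stopped at about 55% conversion
Reagents that add atoms: none
Why: Lipase-catalysed kinetic resolution by transesterification, in which the empirical size rule for secondary carbinols (small arm CH2OSi, large arm the α-branched ring) predicts acetylation of the (1′S) antipode, so that the (2S,3R,1′R) alcohol, whose chlorine-bearing centre is tied to the carbinol within the single diastereomer, should be recovered unchanged under neutral conditions that spare the β-chloro ketone.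

Step 3
Reactants: 4 (2S,3R)-3-chloro-2-[(1R)-2-(tert-butyldiphenylsilyloxy)-1-hydroxyethyl]-4,4-dimethylcyclopentan-1-one
Product: 6 (2Z,3S)-3-chloro-4,4-dimethyl-2-[2-(tert-butyldiphenylsilyloxy)ethylidene]cyclopentan-1-one, via methanesulfonate 5 (not isolated)
Conditions: MsCl, Et3N, CH2Cl2, −30 to 0 °C; cold aq NH4Cl
Reagents that add atoms: none
Why: Aldol dehydration by mesylation and E1cB elimination, in which the sulfonate on the freely rotating exocyclic carbon is a far better leaving group than the ring chloride and the stepwise path through the enolate should give the more stable alkene with the CH2OSi arm anti to the carbonyl and syn to C5 (Z by the sequence rules because chlorine outranks oxygen), as is usual for conjugate addition–aldol–dehydration sequences on cyclopentenones.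

Step 4
Reactants: 6 (2Z,3S)-3-chloro-4,4-dimethyl-2-[2-(tert-butyldiphenylsilyloxy)ethylidene]cyclopentan-1-one
Product: 7 (4S,5Z)-4-chloro-3,3-dimethyl-5-[2-(tert-butyldiphenylsilyloxy)ethylidene]-1-(trimethylsilyloxy)cyclopent-1-ene
Conditions: Me3SiCl, LiN(iPr)2, THF, −78 °C (in situ quench); used crude
Reagents that add atoms: chlorotrimethylsilane, C[Si](C)(C)Cl
Why: Kinetic silyl enol ether formation, in which the hindered amide removes a proton from the only enolisable α-carbon (the ring CH2 between carbonyl and CMe2, the other α-carbon being fully substituted) faster than a vinylogous γ-proton, and immediate O-silylation prevents enolate equilibration and loss of the allylic chloride.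

Step 5
Reactants: 7 (4S,5Z)-4-chloro-3,3-dimethyl-5-[2-(tert-butyldiphenylsilyloxy)ethylidene]-1-(trimethylsilyloxy)cyclopent-1-ene
Product: 8 (1R,2Z,3S,5S)-3-chloro-4,4-dimethyl-2-[2-(tert-butyldiphenylsilyloxy)ethylidene]-1-(trimethylsilyloxy)bicyclo[3.1.0]hexane
Conditions: Et2Zn, CH2I2, CH2Cl2, 0 °C; pyridine, then aq NaHCO3
Reagents that add atoms: diiodomethane, ICI
Why: Simmons–Smith cyclopropanation (Furukawa modification), in which the electrophilic carbenoid EtZnCH2I selects the electron-rich enol ether double bond over the exocyclic alkene that is deactivated by its allylic chlorine and allylic silyloxy group and should add mainly anti to the chloride, a facial preference that is immaterial because both new stereocentres become trigonal in step 6.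

Step 6
Reactants: 8 (1R,2Z,3S,5S)-3-chloro-4,4-dimethyl-2-[2-(tert-butyldiphenylsilyloxy)ethylidene]-1-(trimethylsilyloxy)bicyclo[3.1.0]hexane
Product: 9 (2Z,3R,5R)-5-bromo-3-chloro-4,4-dimethyl-2-[2-(tert-butyldiphenylsilyloxy)ethylidene]cyclohexan-1-one
Conditions: FeBr3 (2.3 equiv), DMF, −20 to 0 °C; cold aq NH4Cl; used at once
Reagents that add atoms: iron tribromide, Br[Fe](Br)Br
Why: Exchange of the trimethylsilyl group for iron gives an alkoxide of trivalent iron, inner-sphere electron transfer (trivalent to divalent iron) produces an oxygen-centred radical at C1, β-scission of the fused C1–C3 bond gives the C1 ketone and a secondary radical at C3, and this radical takes a bromine atom from a second FeBr3. The closest known reaction type is the FeCl3-mediated oxidative ring expansion of 1-siloxybicyclo[n.1.0]alkanes to 3-chlorocycloalkanones, a member of the oxidative ring-opening halogenations of cyclopropanols. The six-membered ring is not closed by bond formation but arises by ring expansion: the bond shared by the cyclopentane (C1, C3, C4, C5, C6) and the cyclopropane is the one broken, so that the C2 methylene ends up between C1 and C3. The new C3 stereocentre is controlled by C5: A(1,3) strain with the Z-alkylidene arm holds the C5 chlorine pseudo-axial, where it blocks the syn-axial approach to C3, so bromine should be delivered to the opposite face and end equatorial and trans to chlorine, which is also the more stable epimer. The step needs cleavage of the inner instead of the outer cyclopropane bond and radical instead of electrophilic halogenation; the first is secured by the secondary nature of the C3 radical and the strain released, the second by FeBr3, which cannot oxidise bromide to bromine, so that neither the C2 methylene nor the C6=C7 alkene (deactivated by its allylic chlorine and allylic silyloxy group) meets an electrophile, while the quaternary C4 between C3 and C5 excludes β-loss of chlorine from the radical. Because the product ketone can enolise only toward C2, the C3 bromide is prone to base-induced loss, which is why the reaction is kept cold and 9 is reduced at once.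

Step 7
Reactants: 9 (2Z,3R,5R)-5-bromo-3-chloro-4,4-dimethyl-2-[2-(tert-butyldiphenylsilyloxy)ethylidene]cyclohexan-1-one
Product: 10 (1S,2Z,3R,5R)-5-bromo-3-chloro-4,4-dimethyl-2-[2-(tert-butyldiphenylsilyloxy)ethylidene]cyclohexan-1-ol
Conditions: (R)-1-methyl-3,3-diphenyltetrahydro-1H,3H-pyrrolo[1,2-c][1,3,2]oxazaborole ((R)-Me-CBS, 0.5 equiv), BH3·SMe2, THF, −30 °C; MeOH
Reagents that add atoms: none
Why: Corey–Bakshi–Shibata reduction under reagent control, in which the (R)-oxazaborolidine–borane complex binds the carbonyl lone pair on the side of the C2 methylene (small arm) and delivers hydride to the face that gives the (1S) carbinol with OH equatorial and cis to the C3 bromine, a small achiral hydride being avoided because the pseudo-axial C5 chlorine shields exactly that face, while the non-basic medium spares the β-bromo ketone and any residual antipode of 9 should end up as a separable diastereomer.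

Step 8
Reactants: 10 (1S,2Z,3R,5R)-5-bromo-3-chloro-4,4-dimethyl-2-[2-(tert-butyldiphenylsilyloxy)ethylidene]cyclohexan-1-ol
Product: 11 (1S,2Z,3R,5R)-5-bromo-3-chloro-4,4-dimethyl-2-[2-(tert-butyldiphenylsilyloxy)ethylidene]cyclohexyl acetate
Conditions: Ac2O, pyridine, 4-(dimethylamino)pyridine (catalytic), CH2Cl2, 0 °C
Reagents that add atoms: acetic anhydride, CC(=O)OC(C)=O
Why: Acyl transfer (amine-catalysed acetylation) at oxygen with retention at C1, under weakly basic conditions at 0 °C that should not eliminate the secondary bromide now that no carbonyl activates it.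

Step 9
Reactants: 11 (1S,2Z,3R,5R)-5-bromo-3-chloro-4,4-dimethyl-2-[2-(tert-butyldiphenylsilyloxy)ethylidene]cyclohexyl acetate
Product: 12 (1S,2Z,3R,5R)-5-bromo-3-chloro-2-(2-hydroxyethylidene)-4,4-dimethylcyclohexyl acetate
Conditions: HF·pyridine, pyridine, THF, 0 °C to rt
Reagents that add atoms: none
Why: Fluoride-mediated cleavage of the primary silyl ether driven by Si–F bond formation, run with pyridine-buffered HF so that the acetate, the secondary bromide and the allylic chloride are untouched, and without acyl migration because C8 lies trans to C1 across the C6=C7 bond.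

Step 10
Reactants: 12 (1S,2Z,3R,5R)-5-bromo-3-chloro-2-(2-hydroxyethylidene)-4,4-dimethylcyclohexyl acetate
Product: 13 (1S,2Z,3R,5R)-5-bromo-2-(2-bromoethylidene)-3-chloro-4,4-dimethylcyclohexyl acetate
Conditions: CBr4, PPh3, CH2Cl2, 0 °C
Reagents that add atoms: tetrabromomethane, BrC(Br)(Br)Br
Why: Appel reaction, in which the alkoxyphosphonium ion of the primary allylic alcohol is displaced by bromide in an SN2 step at C8 without allylic transposition, no stereocentre being touched and the phosphine being kept limiting so that the product bromide is not quaternised.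

Compound list
1 | 4,4-dimethylcyclopent-2-en-1-one | CC1(C)CC(=O)C=C1 | starting material
2 | 2-(tert-butyldiphenylsilyloxy)acetaldehyde | O=CCO[Si](c1ccccc1)(c1ccccc1)C(C)(C)C | starting material
3 | rac-(2S*,3R*)-3-chloro-2-[(1R*)-2-(tert-butyldiphenylsilyloxy)-1-hydroxyethyl]-4,4-dimethylcyclopentan-1-one (racemate, both enantiomers written) | O=C1CC(C)(C)[C@H](Cl)[C@H]1[C@@H](O)CO[Si](c2ccccc2)(c2ccccc2)C(C)(C)C.O=C1CC(C)(C)[C@@H](Cl)[C@@H]1[C@H](O)CO[Si](c2ccccc2)(c2ccccc2)C(C)(C)C | intermediate
4 | (2S,3R)-3-chloro-2-[(1R)-2-(tert-butyldiphenylsilyloxy)-1-hydroxyethyl]-4,4-dimethylcyclopentan-1-one | O=C1CC(C)(C)[C@H](Cl)[C@H]1[C@@H](O)CO[Si](c2ccccc2)(c2ccccc2)C(C)(C)C | intermediate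
5 | (1R)-2-(tert-butyldiphenylsilyloxy)-1-[(1S,2R)-2-chloro-3,3-dimethyl-5-oxocyclopentyl]ethyl methanesulfonate | O=C1CC(C)(C)[C@H](Cl)[C@H]1[C@@H](OS(C)(=O)=O)CO[Si](c2ccccc2)(c2ccccc2)C(C)(C)C | intermediate (not isolated)
6 | (2Z,3S)-3-chloro-4,4-dimethyl-2-[2-(tert-butyldiphenylsilyloxy)ethylidene]cyclopentan-1-one | O=C1CC(C)(C)[C@H](Cl)/C1=C\CO[Si](c2ccccc2)(c2ccccc2)C(C)(C)C | intermediate
7 | (4S,5Z)-4-chloro-3,3-dimethyl-5-[2-(tert-butyldiphenylsilyloxy)ethylidene]-1-(trimethylsilyloxy)cyclopent-1-ene | C[Si](C)(C)OC1=CC(C)(C)[C@H](Cl)/C1=C\CO[Si](c2ccccc2)(c2ccccc2)C(C)(C)C | intermediate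
8 | (1R,2Z,3S,5S)-3-chloro-4,4-dimethyl-2-[2-(tert-butyldiphenylsilyloxy)ethylidene]-1-(trimethylsilyloxy)bicyclo[3.1.0]hexane (cyclopropane methylene anti to chlorine) | C[Si](C)(C)O[C@]12C[C@H]1C(C)(C)[C@H](Cl)/C2=C\CO[Si](c3ccccc3)(c3ccccc3)C(C)(C)C | intermediate
9 | (2Z,3R,5R)-5-bromo-3-chloro-4,4-dimethyl-2-[2-(tert-butyldiphenylsilyloxy)ethylidene]cyclohexan-1-one | O=C1C[C@@H](Br)C(C)(C)[C@H](Cl)/C1=C\CO[Si](c2ccccc2)(c2ccccc2)C(C)(C)C | intermediate
10 | (1S,2Z,3R,5R)-5-bromo-3-chloro-4,4-dimethyl-2-[2-(tert-butyldiphenylsilyloxy)ethylidene]cyclohexan-1-ol | O[C@H]1C[C@@H](Br)C(C)(C)[C@H](Cl)/C1=C\CO[Si](c2ccccc2)(c2ccccc2)C(C)(C)C | intermediate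
11 | (1S,2Z,3R,5R)-5-bromo-3-chloro-4,4-dimethyl-2-[2-(tert-butyldiphenylsilyloxy)ethylidene]cyclohexyl acetate | CC(=O)O[C@H]1C[C@@H](Br)C(C)(C)[C@H](Cl)/C1=C\CO[Si](c2ccccc2)(c2ccccc2)C(C)(C)C | intermediate
12 | (1S,2Z,3R,5R)-5-bromo-3-chloro-2-(2-hydroxyethylidene)-4,4-dimethylcyclohexyl acetate | CC(=O)O[C@H]1C[C@@H](Br)C(C)(C)[C@H](Cl)/C1=C\CO | intermediate
13 | (1S,2Z,3R,5R)-5-bromo-2-(2-bromoethylidene)-3-chloro-4,4-dimethylcyclohexyl acetate | CC(=O)O[C@H]1C[C@@H](Br)C(C)(C)[C@H](Cl)/C1=C\CBr | target

Total step count: 10. Longest linear sequence: 10 steps.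

Steps most likely to fail

Step 6. What may go wrong: cleavage of the outer instead of the fused cyclopropane bond, halide exchange or allylic transposition at C5/C7 promoted by the Lewis-acidic iron halide, or loss of HBr from the β-bromo ketone. Fallback: the oxidant and the bromine donor would be separated and the free alcohol used. Setting out from 8, methanolysis (K2CO3, MeOH, 0 °C) would give the free cyclopropanol (1R,2Z,3S,5S)-3-chloro-4,4-dimethyl-2-[2-(tert-butyldiphenylsilyloxy)ethylidene]bicyclo[3.1.0]hexan-1-ol F1. This would be oxidised with manganese tris(pyridine-2-carboxylate), Mn(O2CC5H4N)3 (trivalent manganese), in DMF at 0 °C in the presence of excess BrCCl3. The alkoxide bound to trivalent manganese fragments to the same C3 radical, which abstracts bromine from BrCCl3 in a radical atom transfer that involves no electrophilic bromine. The route is rejoined at 9.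

Step 2. What may go wrong: slow or unselective enzymatic acylation, because both arms of the carbinol are bulky. Fallback: the resolution would be moved behind the dehydration and done physically. Setting out from 3, MsCl and Et3N as in step 3 would give the racemic methanesulfonate of 3 F2 (not isolated) and then the racemic (2Z)-3-chloro-4,4-dimethyl-2-[2-(tert-butyldiphenylsilyloxy)ethylidene]cyclopentan-1-one F3. Its enantiomers would be separated by preparative chromatography on a chiral stationary phase (amylose tris(3,5-dimethylphenylcarbamate), supercritical CO2 with iPrOH), the silyl chromophore aiding detection. The (3S) enantiomer is 6, where the route is rejoined.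

Step 7. What may go wrong: insufficient facial selectivity if the substrate bias opposes the catalyst. Fallback: the substrate bias would be used and C1 then inverted. Setting out from 9, iBu2AlH in toluene at −78 °C (bulky hydride approaching from the face remote from the pseudo-axial chlorine) would give the C1 epimer (1R,2Z,3R,5R)-5-bromo-3-chloro-4,4-dimethyl-2-[2-(tert-butyldiphenylsilyloxy)ethylidene]cyclohexan-1-ol F4. A Mitsunobu reaction with acetic acid (PPh3, diisopropyl azodicarboxylate, THF, 0 °C) would invert C1 and install the acetate in the same operation. The route is rejoined at 11.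

Further compounds
F1 | step 6 | (1R,2Z,3S,5S)-3-chloro-4,4-dimethyl-2-[2-(tert-butyldiphenylsilyloxy)ethylidene]bicyclo[3.1.0]hexan-1-ol | O[C@]12C[C@H]1C(C)(C)[C@H](Cl)/C2=C\CO[Si](c3ccccc3)(c3ccccc3)C(C)(C)C
F2 | step 2 | racemic methanesulfonate of 3 (both enantiomers written) | O=C1CC(C)(C)[C@H](Cl)[C@H]1[C@@H](OS(C)(=O)=O)CO[Si](c2ccccc2)(c2ccccc2)C(C)(C)C.O=C1CC(C)(C)[C@@H](Cl)[C@@H]1[C@H](OS(C)(=O)=O)CO[Si](c2ccccc2)(c2ccccc2)C(C)(C)C
F3 | step 2 | racemic (2Z)-3-chloro-4,4-dimethyl-2-[2-(tert-butyldiphenylsilyloxy)ethylidene]cyclopentan-1-one (both enantiomers written) | O=C1CC(C)(C)[C@H](Cl)/C1=C\CO[Si](c2ccccc2)(c2ccccc2)C(C)(C)C.O=C1CC(C)(C)[C@@H](Cl)/C1=C\CO[Si](c2ccccc2)(c2ccccc2)C(C)(C)C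
F4 | step 7 | (1R,2Z,3R,5R)-5-bromo-3-chloro-4,4-dimethyl-2-[2-(tert-butyldiphenylsilyloxy)ethylidene]cyclohexan-1-ol | O[C@@H]1C[C@@H](Br)C(C)(C)[C@H](Cl)/C1=C\CO[Si](c2ccccc2)(c2ccccc2)C(C)(C)C
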